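## Analysis of the target

The target is the 3-O-(3-hydroxy-4,5-dimethoxybenzoyl) ester of (−)-epicatechin: a 2-arylchroman in which the phloroglucinol-type ring A (oxygen at C5, C7 and C8a) is fused to the dihydropyran ring C, with the catechol ring B on C2 and the aroyloxy group on C3. It has two adjacent stereocentres, C2 and C3, both R. The aryl group and the ester oxygen are therefore cis, the less stable of the two relative arrangements. Five free phenols are present: ring B is an oxidisable catechol and ring A is strongly nucleophilic at C6 and C8. C2 is a benzylic ether carbon that epimerises under base or strong acid, and the aryl ester is labile to base. The difficulties are to obtain the 2,3-cis relation with absolute control, to acylate O3 alone among six hydroxyl groups with an acid that carries a phenol of its own, and to keep C2 and C3 intact to the end. The strategy rests on ring A: it carries O1 on C8a and C4 on C4a, on neighbouring carbons, with the C5 oxygen directly beside C4a. That is the substitution pattern left when a 3,5-dialkoxybenzyne takes up an oxygen nucleophile at the remote aryne carbon and an acyl group at the carbon next to the alkoxy group. The C2–C3–C4 unit then corresponds to a 2,3-dioxygenated 3-arylpropanoate whose hydroxyl oxygen becomes O1 and whose ester carbon becomes C4.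

## Retrosynthetic reasoning

**30 to 29.** All five phenols of target 30 are unmasked last from the penta-O-benzyl ester 29 by hydrogenolysis. Benzyl ethers leave O3 as the only free hydroxyl earlier on, and a neutral final step avoids acyl migration and C2 epimerisation.

**29 to 25 and 28.** The acyl–O3 bond is cut, giving alcohol 25 (tetra-O-benzyl epicatechin) and the O-benzylated acid 28, which comes from commercial acid 26. This is the most labile bond, and cutting it joins two fully built halves late. The forward reaction has to acylate a hindered axial secondary alcohol without breaking C3–O.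

**25 to 23, 22 and 21.** The methylene group at C4 is traced back through allyl ether 23 and alcohol 22 to ketone 21. The C4 carbonyl is not part of the target, but it is what an acyl-transfer ring closure leaves behind. Its removal is safe because the derived C4 cation is stabilised by three ring A oxygens. O3 is carried as an allyl ether, which survives fluoride, hydride and acid and is removed without touching benzyl ethers.

**21 to 6 and 17 (key disconnection).** Both ring C bonds to ring A, O1–C8a and C4–C4a, are cut together. Ring A becomes aryne 18, released from silyl triflate 6, and ring C becomes the open-chain silyl ether 17.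
- These two bonds are chosen because the aryne adds a nucleophile and an electrophile to neighbouring carbons in one event, and the benzyloxy group beside the triple bond decides which carbon receives which.
- The gain is that the whole flavan skeleton is assembled from two short fragments after both stereocentres already exist.
- The forward step must generate alkoxide 19 without any proton in the medium. A free hydroxyl is too weak an acid to be deprotonated by fluoride and would hand its proton to the aryl carbon, so the oxygen is carried as its trimethylsilyl ether and is released by the same fluoride that releases the aryne.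
- The aryl caesium 20 must then attack the ester faster than it is quenched.

**17 to 16, 15, 12 and 13.** Silyl ether 17 comes from hydroxy ester 16, and 16 from imide 15 by methanolysis. The bond between the two oxygen-bearing carbons of 15 is cut as a syn glycolate aldol between imide 12 and aldehyde 13. This sets both stereocentres of the target in one well-understood step. Imide 12 is made from acid 9 and auxiliary 10, and 9 from alcohol 7 and bromo acid 8.

**6 to 3, 2 and 1.** The C–Si bond of 6 is traced through aryllithium 4 and phenoxide 5 (silyl shift from oxygen to carbon) to silyl ether 3, bromophenol 2 and phenol 1. The only selectivity needed is bromination ortho to the hydroxyl group, and the two ortho positions of 1 are equivalent.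

## Alternatives that were turned down

**Alternative 1:** Ring A is built last by cutting C4a–C5.
- Forward key step: a base converts keto ester A1, a finished ring C carrying a CH2–CO–CH2–CO2Me chain on its enol ether carbon, into a dienolate. The dienolate attacks the ester through C4a in a Claisen condensation, and the resulting dione tautomerises to the resorcinol A2.
- For: the oxygenation pattern of ring A is inherent in the chain, so no regiochemical question arises. Aromatisation drives the step, and C4 is already a methylene group. On these points it is stronger than the chosen route, which needs two redox steps at C4.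
- Against: A1 must already contain the cis-2-aryl-3-alkoxy dihydropyran, an acid-labile enol ether and a base-sensitive 1,3-dicarbonyl chain, and it needs its own long asymmetric synthesis. After A2 the two new phenols still have to be benzylated before O3 can be freed and acylated.
- Comparison: it spends its effort constructing a ring that is commercial. The chosen route buys ring A as phenol 1 and reaches both key-step partners in three and five steps.

**Alternative 2:** The C2=C3 bond of a flav-2-ene is cut.
- Forward key step: low-valent titanium made from TiCl3 and zinc couples the aldehyde and the ester carbonyl of A3 reductively, closing ring C as the enol ether A4.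
- For: A3 is a simple phenyl ester reachable in few steps, C4 is at the right oxidation level, and oxo–ester coupling is a known reaction type. On the last point it is stronger than the chosen key step, which is new.
- Against: A4 has no stereocentre. Both centres would have to be set afterwards on an acid-sensitive trisubstituted enol ether. Syn hydroboration places H on C2 and boron on C3 on the same face, which gives the 2,3-trans relation, so an oxidation and reduction at C3 would have to follow, and enantiocontrol in such a hydroboration is weak. The electron-rich aryl ester is a poor acceptor and the arylacetaldehyde is prone to pinacol coupling.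
- Comparison: the chosen route offers instead absolute and relative control from an auxiliary aldol before ring closure, with no inversion needed.

**Alternative 3:** O1–C2 and C3–C4 are cut together.
- Forward key step: a chiral phosphoric acid dehydrates salicyl alcohol A5 to the o-quinone methide A6, which adds the Z-enol ester A7 across O1 and C4 to give A8, identical with 29.
- For: it is the most convergent plan. Ring C, both stereocentres and the ester are made in one step, the cis relation comes from the Z geometry, and no C4 redox or O3 protecting group is needed. In step economy it is clearly stronger than the chosen route.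
- Against: regio-, diastereo- and enantioselectivity all rest on one unprecedented event.
  - The required regiochemistry needs the styrene-type polarisation of A7 to override the enol-ester polarisation, which points the other way.
  - The acyloxy group makes the alkene a poor nucleophile, and a stepwise path through the C2 benzylic cation would allow rotation to the trans product.
  - A6 has an unsubstituted methylene terminus, oligomerises easily and offers the catalyst little to hold.
- Comparison: the chosen route is about three times longer but divides the risk. Stereochemistry comes from a reliable aldol, the new step needs only regiocontrol, and known chemistry can replace it if it fails.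

Key step: step 9

Remark: 3,5-bis(benzyloxy)phenol (1), the O,O-dibenzyl ether of phloroglucinol, is taken as a commercial compound; the C4 epimers of alcohol 22 are carried on together because C4 becomes a methylene group in step 11.

## Route

Step 1
Reactants: 1 3,5-bis(benzyloxy)phenol
Product: 2 2-bromo-3,5-bis(benzyloxy)phenol
Conditions: NBS (1.0 equiv), i-Pr2NH (0.1 equiv), CH2Cl2, −78 → 0 °C
Reagents that add atoms: N-bromosuccinimide, O=C1CCC(=O)N1Br
Why: Amine-catalysed ortho-selective electrophilic bromination of a phenol, in which the N-bromoamine is delivered through hydrogen bonding to the hydroxyl group; the two ortho positions are equivalent, and one equivalent at low temperature limits para attack and dibromination.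

Step 2
Reactants: 2 2-bromo-3,5-bis(benzyloxy)phenol
Product: 3 [2-bromo-3,5-bis(benzyloxy)phenoxy]trimethylsilane
Conditions: (Me3Si)2NH, THF, 65 °C; evaporation
Reagents that add atoms: hexamethyldisilazane, C[Si](C)(C)N[Si](C)(C)C
Why: O-silylation of a phenol with hexamethyldisilazane; ammonia is the only by-product, so the crude silyl ether can be used after evaporation.

Step 3
Reactants: 3 [2-bromo-3,5-bis(benzyloxy)phenoxy]trimethylsilane
Product: 6 3,5-bis(benzyloxy)-2-(trimethylsilyl)phenyl trifluoromethanesulfonate, via aryllithium 4 (not isolated), via lithium 2-silylphenoxide 5 (not isolated)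
Conditions: n-BuLi, THF, −100 → −80 °C; then Tf2O, −100 → −80 °C
Reagents that add atoms: trifluoromethanesulfonic anhydride, O=S(=O)(OS(=O)(=O)C(F)(F)F)C(F)(F)F
Why: Bromine–lithium exchange is faster than benzylic deprotonation at this temperature; the aryllithium undergoes the anionic 1,3-silyl shift from oxygen to carbon (retro-Brook rearrangement), and the phenoxide is triflated in the same flask, the standard route to o-silylaryl triflates.

Step 4
Reactants: 7 prop-2-en-1-ol (allyl alcohol); 8 bromoacetic acid
Product: 9 2-(allyloxy)acetic acid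
Conditions: NaH (2.5 equiv), THF, 0 → 65 °C; then 1 M HCl
Reagents that add atoms: none
Why: Williamson ether synthesis; sodium allyloxide displaces bromide from the bromoacetate salt by SN2.

Step 5
Reactants: 9 2-(allyloxy)acetic acid; 10 (S)-4-benzyloxazolidin-2-one
Product: 12 (S)-3-[2-(allyloxy)acetyl]-4-benzyloxazolidin-2-one, via mixed pivalic anhydride 11 (not isolated)
Conditions: t-BuCOCl, Et3N, THF, −20 °C; then LiCl, 10, −20 → 20 °C
Reagents that add atoms: none
Why: N-acylation of the oxazolidinone through a mixed anhydride; the pivaloyl carbonyl is shielded, so the glycolyl carbonyl is the one attacked, and LiCl with Et3N makes the auxiliary nucleophilic enough without a strong base.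

Step 6
Reactants: 12 (S)-3-[2-(allyloxy)acetyl]-4-benzyloxazolidin-2-one; 13 3,4-bis(benzyloxy)benzaldehyde
Product: 15 (S)-3-{(2S,3R)-2-(allyloxy)-3-[3,4-bis(benzyloxy)phenyl]-3-hydroxypropanoyl}-4-benzyloxazolidin-2-one, via Z-boron enolate 14 (not isolated)
Conditions: Bu2BOTf, Et3N, CH2Cl2, −78 → 0 °C; 13, −78 → 0 °C; then pH 7 buffer, MeOH, 30% H2O2, 0 °C
Reagents that add atoms: none
Why: Evans syn glycolate aldol; the Z-boron enolate reacts through a closed chair transition state, so its geometry gives the 2,3-syn relation, and the benzyl group of the (S)-auxiliary, held with its carbonyl turned away from the enolate oxygen, blocks one enolate face and gives (2S,3R), which maps onto C3 and C2 of the flavan.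

Step 7
Reactants: 15 (S)-3-{(2S,3R)-2-(allyloxy)-3-[3,4-bis(benzyloxy)phenyl]-3-hydroxypropanoyl}-4-benzyloxazolidin-2-one
Product: 16 methyl (2S,3R)-2-(allyloxy)-3-[3,4-bis(benzyloxy)phenyl]-3-hydroxypropanoate
Conditions: MeMgBr, MeOH, CH2Cl2, 0 °C; NH4Cl aq.
Reagents that add atoms: methanol, CO
Why: Transesterification of the imide with methoxymagnesium bromide; chelation by magnesium directs methoxide to the exocyclic carbonyl, and the conditions are mild enough to avoid retro-aldol cleavage and epimerisation of the alpha carbon.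

Step 8
Reactants: 16 methyl (2S,3R)-2-(allyloxy)-3-[3,4-bis(benzyloxy)phenyl]-3-hydroxypropanoate
Product: 17 methyl (2S,3R)-2-(allyloxy)-3-[3,4-bis(benzyloxy)phenyl]-3-[(trimethylsilyl)oxy]propanoate
Conditions: Me3SiCl, imidazole, CH2Cl2, 0 °C; non-aqueous work-up
Reagents that add atoms: chlorotrimethylsilane, C[Si](C)(C)Cl
Why: O-silylation of a secondary alcohol; it removes the only acidic proton and turns the oxygen into a nucleophile that fluoride can release on demand.

Step 9
Reactants: 6 3,5-bis(benzyloxy)-2-(trimethylsilyl)phenyl trifluoromethanesulfonate; 17 methyl (2S,3R)-2-(allyloxy)-3-[3,4-bis(benzyloxy)phenyl]-3-[(trimethylsilyl)oxy]propanoate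
Product: 21 (2R,3S)-3-(allyloxy)-5,7-bis(benzyloxy)-2-[3,4-bis(benzyloxy)phenyl]chroman-4-one (2,3-cis), via aryne 18 (not isolated), via caesium alkoxide 19 (not isolated), via aryl caesium ether 20 (not isolated)
Conditions: CsF (2.5 equiv), 18-crown-6 (0.5 equiv), THF, 0 → 20 °C, 6 (1.2 equiv) and 17 added together over 2 h; pH 7 buffer
Reagents that add atoms: none
Why: Proposed new method: fluoride removes the O-silyl group of 17 to give the proton-free caesium alkoxide 19 and the C-silyl group of 6 to give aryne 18 with loss of triflate; 19 adds through oxygen to the aryne carbon remote from the flanking benzyloxy group, the aryl caesium 20 attacks the methyl ester carbon of its own chain, and the tetrahedral intermediate expels methoxide, which is silylated by 6 or 17 and so carries the reaction on instead of remaining as a base. The closest known reaction types are the aryne annulation of methyl salicylates to xanthones (phenoxide addition, then acyl substitution by the aryl anion), the insertion of arynes into O–H bonds of aliphatic alcohols, and the fluoride-triggered addition of silylated heteroatom nucleophiles to arynes; new here are a secondary aliphatic alkoxide carrying two stereocentres and an aliphatic ester as acyl acceptor. Ring C closes in the second event by 6-exo-trig attack of C4a on the ester carbonyl, after O1–C8a has formed intermolecularly. No stereocentre is created: the C2–O1 bond of 17 is never broken and C3 is not deprotonated, so the syn (2S,3R) arrangement becomes the 2,3-cis (2R,3S) chromanone. The selectivity the step needs is regiochemical, and the benzyloxy group next to the triple bond of 18 secures it: attack at the distal carbon leaves the negative charge on the carbon beside the C–O bond, where it is stabilised inductively, so oxygen ends on C8a and the carbanion on C4a next to C5. Acylation must outrun protonation and C-silylation of 20; the six-membered transition state, the absence of any O–H or acidic C–H in the medium (silyl ether in place of the alcohol, THF in place of MeCN) and slow joint addition favour it. Low temperature, only a small excess of 6 and a neutral quench keep C3, now alpha to a ketone, from epimerising to the more stable trans isomer.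

Step 10
Reactants: 21 (2R,3S)-3-(allyloxy)-5,7-bis(benzyloxy)-2-[3,4-bis(benzyloxy)phenyl]chroman-4-one
Product: 22 (2R,3R)-3-(allyloxy)-5,7-bis(benzyloxy)-2-[3,4-bis(benzyloxy)phenyl]chroman-4-ol (2,3-cis, both C4 epimers)
Conditions: NaBH4, CeCl3·7H2O, MeOH/THF, −40 → 0 °C
Reagents that add atoms: none
Why: Luche-type 1,2-reduction; CeCl3 activates the ketone and gives less basic alkoxyborohydrides, so hydride transfer should outrun enolisation toward C3; the new C4 centre is not controlled (attack anti to the axial C3 alkoxy group should favour the 3,4-cis alcohol) and is removed in step 11.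

Step 11
Reactants: 22 (2R,3R)-3-(allyloxy)-5,7-bis(benzyloxy)-2-[3,4-bis(benzyloxy)phenyl]chroman-4-ol
Product: 23 (2R,3R)-3-(allyloxy)-5,7-bis(benzyloxy)-2-[3,4-bis(benzyloxy)phenyl]chroman
Conditions: Et3SiH (5 equiv), CF3CO2H, CH2Cl2, −40 → 0 °C
Reagents that add atoms: none
Why: Ionic hydrogenation; the acid ionises the C4 alcohol to a benzylic cation stabilised by O1 and the C5 and C7 oxygens, and Et3SiH transfers hydride to it; C2 and C3 take no part, so the cis relation is kept.

Step 12
Reactants: 23 (2R,3R)-3-(allyloxy)-5,7-bis(benzyloxy)-2-[3,4-bis(benzyloxy)phenyl]chroman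
Product: 25 (2R,3R)-5,7-bis(benzyloxy)-2-[3,4-bis(benzyloxy)phenyl]chroman-3-ol, via prop-1-enyl ether 24 (not isolated)
Conditions: [Ir(cod)(PMePh2)2]PF6 (2 mol%, activated with H2), THF, 20 °C; then 1 M HCl, THF, 20 °C
Reagents that add atoms: none
Why: Allyl ether cleavage by iridium-catalysed isomerisation to the prop-1-enyl ether, then acid hydrolysis of the enol ether; the C3–O bond is not broken and benzyl ethers are inert to both stages.

Step 13
Reactants: 26 3-hydroxy-4,5-dimethoxybenzoic acid
Product: 28 3-(benzyloxy)-4,5-dimethoxybenzoic acid, via benzyl ester 27 (not isolated)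
Conditions: BnBr, K2CO3, DMF, 60 °C; then NaOH, MeOH/H2O, 65 °C; HCl
Reagents that add atoms: benzyl bromide, BrCc1ccccc1; sodium hydroxide, [Na+].[OH-]
Why: Williamson benzylation of the phenol and the carboxylate, then saponification of the benzyl ester in the same flask; the aryl benzyl ether is stable to hydroxide.

Step 14
Reactants: 25 (2R,3R)-5,7-bis(benzyloxy)-2-[3,4-bis(benzyloxy)phenyl]chroman-3-ol; 28 3-(benzyloxy)-4,5-dimethoxybenzoic acid
Product: 29 (2R,3R)-5,7-bis(benzyloxy)-2-[3,4-bis(benzyloxy)phenyl]chroman-3-yl 3-(benzyloxy)-4,5-dimethoxybenzoate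
Conditions: DCC, DMAP, CH2Cl2, 0 → 20 °C
Reagents that add atoms: none
Why: Steglich esterification; DMAP relays the O-acylisourea as an acylpyridinium that acylates the hindered axial alcohol; the C3–O bond is not broken, so the configuration is retained, and no other hydroxyl is free.

Step 15
Reactants: 29 (2R,3R)-5,7-bis(benzyloxy)-2-[3,4-bis(benzyloxy)phenyl]chroman-3-yl 3-(benzyloxy)-4,5-dimethoxybenzoate
Product: 30 (2R,3R)-2-(3,4-dihydroxyphenyl)-5,7-dihydroxychroman-3-yl 3-hydroxy-4,5-dimethoxybenzoate
Conditions: H2 (1 atm), Pd(OH)2/C, THF/MeOH, 20 °C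
Reagents that add atoms: none
Why: Hydrogenolysis of five benzyl ethers under neutral conditions; the aryl ester, the methyl ethers and the chroman C2–O1 bond should survive, and no base is present that could epimerise C2 or move the acyl group.

## Compound list

1 | 3,5-bis(benzyloxy)phenol | Oc1cc(OCc2ccccc2)cc(OCc2ccccc2)c1 | starting material
2 | 2-bromo-3,5-bis(benzyloxy)phenol | Oc1cc(OCc2ccccc2)cc(OCc2ccccc2)c1Br | intermediate
3 | [2-bromo-3,5-bis(benzyloxy)phenoxy]trimethylsilane | C[Si](C)(C)Oc1cc(OCc2ccccc2)cc(OCc2ccccc2)c1Br | intermediate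
4 | [2,4-bis(benzyloxy)-6-(trimethylsilyloxy)phenyl]lithium | C[Si](C)(C)Oc1cc(OCc2ccccc2)cc(OCc2ccccc2)c1[Li] | intermediate
5 | lithium 3,5-bis(benzyloxy)-2-(trimethylsilyl)phenoxide | [Li+].[O-]c1cc(OCc2ccccc2)cc(OCc2ccccc2)c1[Si](C)(C)C | intermediate
6 | 3,5-bis(benzyloxy)-2-(trimethylsilyl)phenyl trifluoromethanesulfonate | C[Si](C)(C)c1c(OS(=O)(=O)C(F)(F)F)cc(OCc2ccccc2)cc1OCc1ccccc1 | intermediate
7 | prop-2-en-1-ol (allyl alcohol) | C=CCO | starting material
8 | bromoacetic acid | OC(=O)CBr | starting material
9 | 2-(allyloxy)acetic acid | C=CCOCC(=O)O | intermediate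
10 | (S)-4-benzyloxazolidin-2-one | O=C1N[C@@H](Cc2ccccc2)CO1 | starting material
11 | 2-(allyloxy)acetic pivalic anhydride | C=CCOCC(=O)OC(=O)C(C)(C)C | intermediate
12 | (S)-3-[2-(allyloxy)acetyl]-4-benzyloxazolidin-2-one | C=CCOCC(=O)N1C(=O)OC[C@@H]1Cc1ccccc1 | intermediate
13 | 3,4-bis(benzyloxy)benzaldehyde | O=Cc1ccc(OCc2ccccc2)c(OCc2ccccc2)c1 | starting material
14 | (S)-3-[(Z)-2-(allyloxy)-1-(dibutylboryloxy)ethenyl]-4-benzyloxazolidin-2-one | C=CCO/C=C(\OB(CCCC)CCCC)N1C(=O)OC[C@@H]1Cc1ccccc1 | intermediate
15 | (S)-3-{(2S,3R)-2-(allyloxy)-3-[3,4-bis(benzyloxy)phenyl]-3-hydroxypropanoyl}-4-benzyloxazolidin-2-one | O=C([C@@H](OCC=C)[C@H](O)c1ccc(OCc2ccccc2)c(OCc2ccccc2)c1)N1C(=O)OC[C@@H]1Cc1ccccc1 | intermediate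
16 | methyl (2S,3R)-2-(allyloxy)-3-[3,4-bis(benzyloxy)phenyl]-3-hydroxypropanoate | COC(=O)[C@@H](OCC=C)[C@H](O)c1ccc(OCc2ccccc2)c(OCc2ccccc2)c1 | intermediate
17 | methyl (2S,3R)-2-(allyloxy)-3-[3,4-bis(benzyloxy)phenyl]-3-[(trimethylsilyl)oxy]propanoate | COC(=O)[C@@H](OCC=C)[C@H](O[Si](C)(C)C)c1ccc(OCc2ccccc2)c(OCc2ccccc2)c1 | intermediate
18 | 3,5-bis(benzyloxy)benzyne | C1#CC(OCc2ccccc2)=CC(OCc2ccccc2)=C1 | intermediate
19 | caesium alkoxide of methyl (2S,3R)-2-(allyloxy)-3-[3,4-bis(benzyloxy)phenyl]-3-hydroxypropanoate | COC(=O)[C@@H](OCC=C)[C@H]([O-])c1ccc(OCc2ccccc2)c(OCc2ccccc2)c1.[Cs+] | intermediate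
20 | methyl (2S,3R)-2-(allyloxy)-3-[3,4-bis(benzyloxy)phenyl]-3-[3,5-bis(benzyloxy)-2-caesiophenoxy]propanoate | COC(=O)[C@@H](OCC=C)[C@H](Oc1cc(OCc2ccccc2)cc(OCc2ccccc2)[c-]1)c1ccc(OCc2ccccc2)c(OCc2ccccc2)c1.[Cs+] | intermediate
21 | (2R,3S)-3-(allyloxy)-5,7-bis(benzyloxy)-2-[3,4-bis(benzyloxy)phenyl]chroman-4-one | C=CCO[C@@H]1C(=O)c2c(OCc3ccccc3)cc(OCc3ccccc3)cc2O[C@@H]1c1ccc(OCc2ccccc2)c(OCc2ccccc2)c1 | intermediate
22 | (2R,3R)-3-(allyloxy)-5,7-bis(benzyloxy)-2-[3,4-bis(benzyloxy)phenyl]chroman-4-ol (C4 epimers) | C=CCO[C@@H]1C(O)c2c(OCc3ccccc3)cc(OCc3ccccc3)cc2O[C@@H]1c1ccc(OCc2ccccc2)c(OCc2ccccc2)c1 | intermediate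
23 | (2R,3R)-3-(allyloxy)-5,7-bis(benzyloxy)-2-[3,4-bis(benzyloxy)phenyl]chroman | C=CCO[C@@H]1Cc2c(OCc3ccccc3)cc(OCc3ccccc3)cc2O[C@@H]1c1ccc(OCc2ccccc2)c(OCc2ccccc2)c1 | intermediate
24 | (2R,3R)-5,7-bis(benzyloxy)-2-[3,4-bis(benzyloxy)phenyl]-3-[(E)-prop-1-enyloxy]chroman | C/C=C/O[C@@H]1Cc2c(OCc3ccccc3)cc(OCc3ccccc3)cc2O[C@@H]1c1ccc(OCc2ccccc2)c(OCc2ccccc2)c1 | intermediate
25 | (2R,3R)-5,7-bis(benzyloxy)-2-[3,4-bis(benzyloxy)phenyl]chroman-3-ol | O[C@@H]1Cc2c(OCc3ccccc3)cc(OCc3ccccc3)cc2O[C@@H]1c1ccc(OCc2ccccc2)c(OCc2ccccc2)c1 | intermediate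
26 | 3-hydroxy-4,5-dimethoxybenzoic acid | COc1cc(C(=O)O)cc(O)c1OC | starting material
27 | benzyl 3-(benzyloxy)-4,5-dimethoxybenzoate | COc1cc(C(=O)OCc2ccccc2)cc(OCc2ccccc2)c1OC | intermediate
28 | 3-(benzyloxy)-4,5-dimethoxybenzoic acid | COc1cc(C(=O)O)cc(OCc2ccccc2)c1OC | intermediate
29 | (2R,3R)-5,7-bis(benzyloxy)-2-[3,4-bis(benzyloxy)phenyl]chroman-3-yl 3-(benzyloxy)-4,5-dimethoxybenzoate | COc1cc(C(=O)O[C@@H]2Cc3c(OCc4ccccc4)cc(OCc4ccccc4)cc3O[C@@H]2c2ccc(OCc3ccccc3)c(OCc3ccccc3)c2)cc(OCc2ccccc2)c1OC | intermediate
30 | (2R,3R)-2-(3,4-dihydroxyphenyl)-5,7-dihydroxychroman-3-yl 3-hydroxy-4,5-dimethoxybenzoate | COc1cc(C(=O)O[C@@H]2Cc3c(O)cc(O)cc3O[C@@H]2c2ccc(O)c(O)c2)cc(O)c1OC | target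

## Step count and least certain steps

Total: 15 steps. Longest linear sequence: 11 steps (steps 4 to 12, then 14 and 15, from 7 and 8 to 30).

**Step 9 (key step).** Several processes could divert it.
- The naked alkoxide 19 may be lost before it meets aryne 18, by retro-aldol fragmentation or by acting as a base on the alpha C–H of 17, which leads to beta-elimination.
- Aryl caesium 20 may be C-silylated or protonated before it reaches the ester.
- The expelled methoxide may add to 18 instead of being silylated.
- C3 of 21 may epimerise, since the trans chromanone is the more stable isomer.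
- Fallback (known chemistry), setting out from 16 and 6 and coming back at 21: the free alcohol 16 and 6 are combined with CsF in MeCN at 20 °C, where the hydroxyl proton and the solvent quench the aryl anion, so the aryne inserts into the O–H bond and gives methyl (2S,3R)-2-(allyloxy)-3-[3,4-bis(benzyloxy)phenyl]-3-[3,5-bis(benzyloxy)phenoxy]propanoate F1. LiOH in THF/H2O at 0 °C gives (2S,3R)-2-(allyloxy)-3-[3,4-bis(benzyloxy)phenyl]-3-[3,5-bis(benzyloxy)phenoxy]propanoic acid F2. (CF3CO)2O in CH2Cl2 at 0 °C then closes ring C by intramolecular Friedel–Crafts acylation, for which the two positions ortho to the ether oxygen on the phloroglucinol-type ring are equivalent, giving 21.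

**Step 10.** The risk is epimerisation at C3 by enolisation under the basic hydride conditions before hydride transfer, because the ketone is deactivated by three donor oxygens and reduces slowly.
- Fallback, setting out from 22 obtained together with its C3 epimer and coming back at 25: no separation is attempted. The mixture of 22 and (2R,3S)-3-(allyloxy)-5,7-bis(benzyloxy)-2-[3,4-bis(benzyloxy)phenyl]chroman-4-ol F3 is taken through steps 11 and 12. These turn F3 into (2R,3S)-3-(allyloxy)-5,7-bis(benzyloxy)-2-[3,4-bis(benzyloxy)phenyl]chroman F4, then (2R,3S)-5,7-bis(benzyloxy)-2-[3,4-bis(benzyloxy)phenyl]-3-[(E)-prop-1-enyloxy]chroman F5, and then (2R,3S)-5,7-bis(benzyloxy)-2-[3,4-bis(benzyloxy)phenyl]chroman-3-ol F6 beside 25. Dess–Martin periodinane in CH2Cl2 oxidises both alcohols to the single ketone (2R)-5,7-bis(benzyloxy)-2-[3,4-bis(benzyloxy)phenyl]chroman-3-one F7. LiBH(s-Bu)3 in THF at −78 °C then adds hydride from the face away from the C2 aryl group and gives 25 alone.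

**Step 11.** The C4 cation may lose the C3 proton to give the enol ether, whose reprotonation and reduction would scramble C3. It may also alkylate ring A of a second molecule, because that ring is a strong nucleophile.
- Fallback, setting out from 22 and coming back at 25, with a radical in place of the cation: the allyl group is removed first under the conditions of step 12, through (2R,3R)-5,7-bis(benzyloxy)-2-[3,4-bis(benzyloxy)phenyl]-3-[(E)-prop-1-enyloxy]chroman-4-ol F8, to give (2R,3R)-5,7-bis(benzyloxy)-2-[3,4-bis(benzyloxy)phenyl]chroman-3,4-diol F9. 1,1'-Thiocarbonyldiimidazole in toluene converts its 3,4-cis epimer, expected to be the main one, into the cis-fused cyclic 3,4-O-thiocarbonate of the 2,3-cis-3,4-cis diol F10. Bu3SnH with AIBN in toluene at 80 °C cleaves the C4–O bond, because that gives the benzylic radical, and mild basic hydrolysis of the residue on O3 gives 25.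

**Step 1.** Bromination may go para to the hydroxyl group or twice, since all three ring positions are activated by all three oxygens.
- Fallback, setting out from 1 and coming back at 6: i-PrNCO with Et3N (cat.) gives 3,5-bis(benzyloxy)phenyl N-isopropylcarbamate F11. N-Silylation in the flask (Me3SiOTf, TMEDA, Et2O), ortho-lithiation with n-BuLi at −78 °C between the carbamate and a benzyloxy group, and Me3SiCl give 3,5-bis(benzyloxy)-2-(trimethylsilyl)phenyl N-isopropylcarbamate F12. Et2NH and DBU in MeCN at 40 °C release 3,5-bis(benzyloxy)-2-(trimethylsilyl)phenol F13, which is triflated in the same flask with PhNTf2 to give 6.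

## Further compounds

F1 | step 9 | methyl (2S,3R)-2-(allyloxy)-3-[3,4-bis(benzyloxy)phenyl]-3-[3,5-bis(benzyloxy)phenoxy]propanoate | COC(=O)[C@@H](OCC=C)[C@H](Oc1cc(OCc2ccccc2)cc(OCc2ccccc2)c1)c1ccc(OCc2ccccc2)c(OCc2ccccc2)c1
F2 | step 9 | (2S,3R)-2-(allyloxy)-3-[3,4-bis(benzyloxy)phenyl]-3-[3,5-bis(benzyloxy)phenoxy]propanoic acid | OC(=O)[C@@H](OCC=C)[C@H](Oc1cc(OCc2ccccc2)cc(OCc2ccccc2)c1)c1ccc(OCc2ccccc2)c(OCc2ccccc2)c1
F3 | step 10 | (2R,3S)-3-(allyloxy)-5,7-bis(benzyloxy)-2-[3,4-bis(benzyloxy)phenyl]chroman-4-ol (2,3-trans, C4 epimers) | C=CCO[C@H]1C(O)c2c(OCc3ccccc3)cc(OCc3ccccc3)cc2O[C@@H]1c1ccc(OCc2ccccc2)c(OCc2ccccc2)c1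
F4 | step 10 | (2R,3S)-3-(allyloxy)-5,7-bis(benzyloxy)-2-[3,4-bis(benzyloxy)phenyl]chroman | C=CCO[C@H]1Cc2c(OCc3ccccc3)cc(OCc3ccccc3)cc2O[C@@H]1c1ccc(OCc2ccccc2)c(OCc2ccccc2)c1
F5 | step 10 | (2R,3S)-5,7-bis(benzyloxy)-2-[3,4-bis(benzyloxy)phenyl]-3-[(E)-prop-1-enyloxy]chroman | C/C=C/O[C@H]1Cc2c(OCc3ccccc3)cc(OCc3ccccc3)cc2O[C@@H]1c1ccc(OCc2ccccc2)c(OCc2ccccc2)c1
F6 | step 10 | (2R,3S)-5,7-bis(benzyloxy)-2-[3,4-bis(benzyloxy)phenyl]chroman-3-ol | O[C@H]1Cc2c(OCc3ccccc3)cc(OCc3ccccc3)cc2O[C@@H]1c1ccc(OCc2ccccc2)c(OCc2ccccc2)c1
F7 | step 10 | (2R)-5,7-bis(benzyloxy)-2-[3,4-bis(benzyloxy)phenyl]chroman-3-one | O=C1Cc2c(OCc3ccccc3)cc(OCc3ccccc3)cc2O[C@@H]1c1ccc(OCc2ccccc2)c(OCc2ccccc2)c1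
F8 | step 11 | (2R,3R)-5,7-bis(benzyloxy)-2-[3,4-bis(benzyloxy)phenyl]-3-[(E)-prop-1-enyloxy]chroman-4-ol (C4 epimers) | C/C=C/O[C@@H]1C(O)c2c(OCc3ccccc3)cc(OCc3ccccc3)cc2O[C@@H]1c1ccc(OCc2ccccc2)c(OCc2ccccc2)c1
F9 | step 11 | (2R,3R)-5,7-bis(benzyloxy)-2-[3,4-bis(benzyloxy)phenyl]chroman-3,4-diol (C4 epimers) | O[C@@H]1C(O)c2c(OCc3ccccc3)cc(OCc3ccccc3)cc2O[C@@H]1c1ccc(OCc2ccccc2)c(OCc2ccccc2)c1
F10 | step 11 | cis-fused cyclic 3,4-O-thiocarbonate of the 2,3-cis-3,4-cis epimer of F9 | S=C1O[C@@H]2c3c(OCc4ccccc4)cc(OCc4ccccc4)cc3O[C@H](c3ccc(OCc4ccccc4)c(OCc4ccccc4)c3)[C@@H]2O1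
F11 | step 1 | 3,5-bis(benzyloxy)phenyl N-isopropylcarbamate | CC(C)NC(=O)Oc1cc(OCc2ccccc2)cc(OCc2ccccc2)c1
F12 | step 1 | 3,5-bis(benzyloxy)-2-(trimethylsilyl)phenyl N-isopropylcarbamate | CC(C)NC(=O)Oc1cc(OCc2ccccc2)cc(OCc2ccccc2)c1[Si](C)(C)C
F13 | step 1 | 3,5-bis(benzyloxy)-2-(trimethylsilyl)phenol | Oc1cc(OCc2ccccc2)cc(OCc2ccccc2)c1[Si](C)(C)C
A1 | alternative 1 | methyl 4-{(2R,3R)-2-[3,4-bis(benzyloxy)phenyl]-3-(methoxymethoxy)-3,4-dihydro-2H-pyran-6-yl}-3-oxobutanoate | COC(=O)CC(=O)CC1=CC[C@@H](OCOC)[C@@H](c2ccc(OCc3ccccc3)c(OCc3ccccc3)c2)O1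
A2 | alternative 1 | (2R,3R)-2-[3,4-bis(benzyloxy)phenyl]-3-(methoxymethoxy)chroman-5,7-diol | COCO[C@@H]1Cc2c(O)cc(O)cc2O[C@@H]1c1ccc(OCc2ccccc2)c(OCc2ccccc2)c1
A3 | alternative 2 | 3,5-bis(benzyloxy)-2-(2-oxoethyl)phenyl 3,4-bis(benzyloxy)benzoate | O=CCc1c(OCc2ccccc2)cc(OCc2ccccc2)cc1OC(=O)c1ccc(OCc2ccccc2)c(OCc2ccccc2)c1
A4 | alternative 2 | 5,7-bis(benzyloxy)-2-[3,4-bis(benzyloxy)phenyl]-4H-chromene | C1=C(c2ccc(OCc3ccccc3)c(OCc3ccccc3)c2)Oc2cc(OCc3ccccc3)cc(OCc3ccccc3)c2C1
A5 | alternative 3 | 3,5-bis(benzyloxy)-2-(hydroxymethyl)phenol | OCc1c(O)cc(OCc2ccccc2)cc1OCc1ccccc1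
A6 | alternative 3 | 3,5-bis(benzyloxy)-6-methylidenecyclohexa-2,4-dien-1-one | C=C1C(=O)C=C(OCc2ccccc2)C=C1OCc1ccccc1
A7 | alternative 3 | (Z)-2-[3,4-bis(benzyloxy)phenyl]ethenyl 3-(benzyloxy)-4,5-dimethoxybenzoate | COc1cc(C(=O)O/C=C\c2ccc(OCc3ccccc3)c(OCc3ccccc3)c2)cc(OCc2ccccc2)c1OC
A8 | alternative 3 | (2R,3R)-5,7-bis(benzyloxy)-2-[3,4-bis(benzyloxy)phenyl]chroman-3-yl 3-(benzyloxy)-4,5-dimethoxybenzoate | COc1cc(C(=O)O[C@@H]2Cc3c(OCc4ccccc4)cc(OCc4ccccc4)cc3O[C@@H]2c2ccc(OCc3ccccc3)c(OCc3ccccc3)c2)cc(OCc2ccccc2)c1OC
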